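Ring B of the target is an α-ketol: the C8 ketone sits next to the oxygen-bearing C9, between the enolisable C7 and the fusion carbon C10. The C7 isopropenyl group, the C9 oxygen and the C10–C9 bond are all equatorial on the trans-decalin, so these centres can be left to thermodynamic control.
Endgame: the C3 angelate and the C9 (E)-3-methylpent-2-enoate are cleaved back to the 3-O-silyl 9-hydroxy-8-ketone.
Key disconnection: C8–C9, made by a thiazolylidene-catalysed intramolecular benzoin reaction of a ring A 8,9-dialdehyde. Ring B is formed last.
Dialdehyde: C7–C8 and the isopropenyl group come from a formaldehyde–ene reaction on a prenyl chain, which is made by Wittig reaction of a lactol. The temporary C7/C9 δ-lactone keeps C9–OH apart from C3–OH.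
Ring A is bought as 2-methylcyclohex-2-enone. It is elaborated by asymmetric conjugate addition (C10–C9) with enolate alkylation (C5–C6), enol triflate methylation (C4–C15) and hydroboration (C3–O, C4–H).

Key step: step 10

Remark: eremophilane numbering is used (ring A = C1–C5, C10; ring B = C5–C10; C11–C13 isopropenyl; C14 on C5; C15 on C4); 19 and 20 form as C7 epimer mixtures, are named and drawn as the 7S epimer, and both epimers go into step 10; the ligand enantiomer that gives 10R in step 1 is to be fixed in a pilot run; acids 22 and 25 are assumed to be bought as the pure E and Z isomers.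

Step 1
Reactants: 1 2-methylcyclohex-2-en-1-one; 2 (chloromethyl)(isopropoxy)dimethylsilane; 3 methyl bromoacetate
Product: 6 methyl [(1S,2R)-2-{[isopropoxy(dimethyl)silyl]methyl}-1-methyl-6-oxocyclohexyl]acetate (5S,10R; C6 trans to C9), via Grignard reagent 4 (not isolated), via chloromagnesium enolate 5 (not isolated)
Conditions: 2, Mg, THF, rt; Cu(OTf)2 (5 mol %), 1-mesityl-3-[(2S)-1-hydroxy-3,3-dimethylbutan-2-yl]-4,5-dihydroimidazolium hexafluorophosphate (6 mol %), Et2O, −30 °C, then 1; then 3, DMPU, −30 °C → rt
Reagents that add atoms: none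
Why: Copper-catalysed asymmetric conjugate addition of a Grignard reagent to an α-methyl cyclic enone with enolate alkylation (tandem vicinal difunctionalisation): the chiral carbene–copper complex chooses the enone face and sets C10, and the tetrasubstituted enolate, whose C10 side chain stands pseudoaxial to avoid the C5 methyl group, is alkylated by the activated halide on the opposite face, which puts C6 trans to C9 and sets the quaternary C5.

Step 2
Reactants: 6 keto ester
Product: 8 methyl [(1S,6R)-6-{[isopropoxy(dimethyl)silyl]methyl}-1-methyl-2-(trifluoromethylsulfonyloxy)cyclohex-2-en-1-yl]acetate, via potassium enolate 7 (not isolated)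
Conditions: KN(SiMe3)2, THF, −78 °C; then PhNTf2, −78 → 0 °C
Reagents that add atoms: N-phenylbis(trifluoromethanesulfonimide), O=S(=O)(N(c1ccccc1)S(=O)(=O)C(F)(F)F)C(F)(F)F
Why: Enolate O-triflation gives a single enol triflate because C5 is quaternary, so the ketone can enolise only towards C3, and because the ketone is more acidic than the hindered ester CH2.

Step 3
Reactants: 8 enol triflate
Product: 9 methyl [(1S,6R)-6-{[isopropoxy(dimethyl)silyl]methyl}-1,2-dimethylcyclohex-2-en-1-yl]acetate
Conditions: Me2Zn, Pd(PPh3)4 (5 mol %), THF, 0 → 40 °C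
Reagents that add atoms: dimethylzinc, C[Zn]C
Why: Negishi coupling of the alkenyl triflate places the C15 methyl group on C4 with the double bond fixed at C3=C4, and the mild organozinc spares the ester and the alkoxysilane, which a methyl carbinol–dehydration sequence would not.

Step 4
Reactants: 9 trisubstituted alkene
Product: 12 (4aS,5R,6R,8aR)-6-hydroxy-4a,5-dimethyloctahydro-3H-isochromen-3-one (trans-fused δ-lactone; C7 carbonyl; ring oxygen on C9; 3R,4R,5S,10R), via alkylborane 10 (not isolated), via diol ester 11 (not isolated)
Conditions: BH3·THF, THF, 0 °C → rt; then KF, KHCO3, 30 % H2O2, THF/MeOH, rt; then pyridinium p-toluenesulfonate (5 mol %), toluene, 60 °C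
Reagents that add atoms: hydrogen peroxide, OO
Why: Hydroboration–oxidation merged with Tamao oxidation: borane adds syn with boron on C3 from the α face opposite the pseudoaxial C5 methyl group, so C4–H and C3–O are both α (equatorial C15 and equatorial C3 oxygen), the one peroxide work-up turns C–B and C–Si into C–O with retention, and the freed C9 hydroxyl lactonises onto the C7 ester, which leaves C3–OH as the only free hydroxyl.

Step 5
Reactants: 12 hydroxy lactone
Product: 13 (4aS,5R,6R,8aR)-6-(tert-butyldimethylsilyloxy)-4a,5-dimethyloctahydro-3H-isochromen-3-one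
Conditions: TBSOTf, 2,6-lutidine, CH2Cl2, 0 °C
Reagents that add atoms: tert-butyldimethylsilyl trifluoromethanesulfonate, CC(C)(C)[Si](C)(C)OS(=O)(=O)C(F)(F)F
Why: Silyl ether formation with the reactive triflate covers the hindered equatorial C3 hydroxyl, the only free one because the C9 oxygen is tied up in the lactone.

Step 6
Reactants: 13 silyl ether lactone
Product: 14 lactol of 13 (C7 hemiacetal; anomer mixture)
Conditions: i-Bu2AlH (1.1 equiv), CH2Cl2, −78 °C; aq potassium sodium tartrate
Reagents that add atoms: none
Why: Partial reduction of a lactone by a dialkylaluminium hydride stops at the lactol because the tetrahedral aluminium alkoxide survives at −78 °C, and the new hemiacetal centre needs no control since it is lost in step 7.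

Step 7
Reactants: 14 lactol; 15 isopropyltriphenylphosphonium iodide
Product: 17 [(1R,2S,3R,4R)-4-(tert-butyldimethylsilyloxy)-2,3-dimethyl-2-(3-methylbut-2-en-1-yl)cyclohexyl]methanol, via phosphorus ylide 16 (not isolated)
Conditions: 15 (3 equiv), n-BuLi, THF, 0 °C; then 14, 0 °C → rt
Reagents that add atoms: none
Why: Wittig olefination of the lactol through its open hydroxy aldehyde form with excess unstabilised ylide builds the C7=C11 prenyl alkene (no alkene geometry arises), frees the C9 hydroxyl and touches no stereocentre.

Step 8
Reactants: 17 prenyl alcohol; 18 paraformaldehyde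
Product: 19 (2S)-2-{[(1S,2R,3R,6R)-3-(tert-butyldimethylsilyloxy)-6-(hydroxymethyl)-1,2-dimethylcyclohexyl]methyl}-3-methylbut-3-en-1-ol (8,9-diol; formed beside its 7R epimer)
Conditions: 18 (1.2 equiv CH2O), Me2AlCl (3 equiv), CH2Cl2, −78 → 0 °C; aq potassium sodium tartrate
Reagents that add atoms: none
Why: Lewis acid-promoted carbonyl–ene reaction of formaldehyde with a trisubstituted alkene: once the first equivalent of Me2AlCl has turned C9–OH into an inert aluminium alkoxide, complexed formaldehyde bonds to the less substituted alkene carbon C7 while a hydrogen leaves a C11 methyl group, which forms C7–C8 and the isopropenyl group at once and without a regiochemical alternative, whereas the new C7 centre is uncontrolled and is left for step 10 to correct.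

Step 9
Reactants: 19 8,9-diol
Product: 20 (2S)-2-{[(1R,2R,3R,6R)-3-(tert-butyldimethylsilyloxy)-6-formyl-1,2-dimethylcyclohexyl]methyl}-3-methylbut-3-enal (ring A 8,9-dialdehyde; beside its 7R epimer)
Conditions: Dess–Martin periodinane (2.6 equiv), NaHCO3, CH2Cl2, 0 °C → rt
Reagents that add atoms: none
Why: Dess–Martin oxidation in a buffered, amine-free medium takes both primary alcohols to the aldehydes without over-oxidation and without a base able to shift the β,γ-double bond, and the crude dialdehyde is used at once.

Step 10
Reactants: 20 ring A 8,9-dialdehyde (both C7 epimers)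
Product: 21 (3R,4R,5R,7S,9S,10R)-3-(tert-butyldimethylsilyloxy)-9-hydroxyeremophil-11-en-8-one (trans-fused ketol)
Conditions: 3-benzyl-5-(2-hydroxyethyl)-4-methylthiazolium chloride (20 mol %), Et3N (50 mol %), degassed t-BuOH/THF 1:1, 0.02 M, 50 °C, Ar
Reagents that add atoms: none
Why: The thiazol-2-ylidene released by Et3N adds to the C8 formyl group, proton transfer gives the Breslow enaminol (an acyl anion equivalent), its C8 carbon attacks the C9 formyl carbon, and a proton shift with loss of the carbene leaves the C8 ketone and a free C9 hydroxyl. The closest known reaction is the thiazolium-catalysed intramolecular benzoin (acyloin) cyclisation of aliphatic 1,6-dialdehydes to 2-hydroxycyclohexanones. Ring B closes in a 6-exo-trig mode through a chair in which the C5–C6 and C10–C9 bonds are both equatorial on ring A, so the trans fusion laid down in step 1 is kept, and C10, being α to a formyl group, could only drift towards this same more stable arrangement. C9 is set by that chair, since an axial C9 oxygen would be 1,3-diaxial to the C5 methyl group, and it stays correctable through the enediol and retro-benzoin, while C7 is α to the C8 carbonyl before and after closure, so amine-mediated enolisation funnels both C7 epimers into the equatorial 7S isomer. The step needs C8 and not C9 as the acyl donor: the C9 formyl group sits on a ring carbon next to the quaternary C5 and resists carbene addition and planarisation to an enaminol, whereas the C8 formyl group hangs on a flexible chain and its adduct C–H is acidified by the adjacent isopropenyl group. Intramolecular aldol adducts (C7 to C9 or C10 to C8) would carry a quaternary α-carbon, cannot dehydrate and revert, and the weak substoichiometric base, the moderate temperature and the non-nucleophilic alcohol are chosen to keep C11=C12 out of conjugation.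

Step 11
Reactants: 21 ketol; 22 (E)-3-methylpent-2-enoic acid
Product: 23 (3R,4R,5R,7S,9S,10R)-3-(tert-butyldimethylsilyloxy)-8-oxoeremophil-11-en-9-yl (E)-3-methylpent-2-enoate
Conditions: N-ethyl-N'-(3-dimethylaminopropyl)carbodiimide hydrochloride (EDC·HCl), 4-(dimethylamino)pyridine (10 mol %), CH2Cl2, 0 °C → rt
Reagents that add atoms: none
Why: Steglich esterification acylates the only free hydroxyl, and the low temperature and small charge of the pyridine catalyst should keep the E-configured β,β-disubstituted acrylate from deconjugation and the ketol from epimerising.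

Step 12
Reactants: 23 silyl ether ester
Product: 24 (3R,4R,5R,7S,9S,10R)-3-hydroxy-8-oxoeremophil-11-en-9-yl (E)-3-methylpent-2-enoate
Conditions: HF·pyridine, pyridine, THF, 0 °C → rt
Reagents that add atoms: none
Why: Fluoride-driven silyl ether cleavage in a weakly acidic, pyridine-buffered medium avoids the basic conditions that would risk acyl migration, epimerisation at C7 or C9, or conjugation of the isopropenyl group.

Step 13
Reactants: 24 C3 alcohol; 25 angelic acid [(Z)-2-methylbut-2-enoic acid]
Product: 27 target CNP0301161.1 (3-angelate 9-[(E)-3-methylpent-2-enoate]; 3R,4R,5R,7S,9S,10R), via mixed anhydride 26 (not isolated)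
Conditions: 25, 2,4,6-trichlorobenzoyl chloride, Et3N, toluene, rt; then 24, 80 °C
Reagents that add atoms: none
Why: Yamaguchi-type esterification through the 2,4,6-trichlorobenzoyl mixed anhydride without a nucleophilic pyridine catalyst is the standard way to transfer an angeloyl group without Z to E isomerisation to the tiglate, and the equatorial C3 hydroxyl is the only nucleophile left.

Compound list
1 | 2-methylcyclohex-2-en-1-one | CC1=CCCCC1=O | starting material
2 | (chloromethyl)(isopropoxy)dimethylsilane | CC(C)O[Si](C)(C)CCl | starting material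
3 | methyl bromoacetate | COC(=O)CBr | starting material
4 | {[isopropoxy(dimethyl)silyl]methyl}magnesium chloride | CC(C)O[Si](C)(C)C[Mg]Cl | intermediate
5 | chloromagnesium enolate (10R) | CC1=C(O[Mg]Cl)CCC[C@H]1C[Si](C)(C)OC(C)C | intermediate
6 | methyl [(1S,2R)-2-{[isopropoxy(dimethyl)silyl]methyl}-1-methyl-6-oxocyclohexyl]acetate | COC(=O)C[C@]1(C)C(=O)CCC[C@H]1C[Si](C)(C)OC(C)C | intermediate
7 | potassium C3=C4 enolate of 6 | COC(=O)C[C@]1(C)C([O-])=CCC[C@H]1C[Si](C)(C)OC(C)C.[K+] | intermediate
8 | C3=C4 enol triflate (5S,10R) | COC(=O)C[C@]1(C)C(OS(=O)(=O)C(F)(F)F)=CCC[C@H]1C[Si](C)(C)OC(C)C | intermediate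
9 | C4-methyl C3=C4 alkene (5S,10R) | COC(=O)C[C@]1(C)C(C)=CCC[C@H]1C[Si](C)(C)OC(C)C | intermediate
10 | 3α-boryl 4β-methyl alkylborane | COC(=O)C[C@]1(C)[C@@H](C)[C@H](B)CC[C@H]1C[Si](C)(C)OC(C)C | intermediate
11 | 3,9-diol methyl ester (3R,4R,5S,10R) | COC(=O)C[C@]1(C)[C@@H](C)[C@H](O)CC[C@H]1CO | intermediate
12 | (4aS,5R,6R,8aR)-6-hydroxy-4a,5-dimethyloctahydro-3H-isochromen-3-one | O=C1C[C@]2(C)[C@@H](C)[C@H](O)CC[C@H]2CO1 | intermediate
13 | 3-O-TBS ether of 12 | O=C1C[C@]2(C)[C@@H](C)[C@H](O[Si](C)(C)C(C)(C)C)CC[C@H]2CO1 | intermediate
14 | lactol of 13 (anomers) | OC1C[C@]2(C)[C@@H](C)[C@H](O[Si](C)(C)C(C)(C)C)CC[C@H]2CO1 | intermediate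
15 | isopropyltriphenylphosphonium iodide | CC(C)[P+](c1ccccc1)(c1ccccc1)c1ccccc1.[I-] | starting material
16 | isopropylidenetriphenylphosphorane | CC(C)=P(c1ccccc1)(c1ccccc1)c1ccccc1 | intermediate
17 | [(1R,2S,3R,4R)-4-(tert-butyldimethylsilyloxy)-2,3-dimethyl-2-(3-methylbut-2-en-1-yl)cyclohexyl]methanol | CC(C)=CC[C@]1(C)[C@@H](C)[C@H](O[Si](C)(C)C(C)(C)C)CC[C@H]1CO | intermediate
18 | paraformaldehyde (as formaldehyde) | C=O | starting material
19 | 8,9-diol (3R,4R,5S,7S,10R; with 7R epimer) | C=C(C)[C@@H](CO)C[C@]1(C)[C@@H](C)[C@H](O[Si](C)(C)C(C)(C)C)CC[C@H]1CO | intermediate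
20 | ring A 8,9-dialdehyde (3R,4R,5R,7S,10R; with 7R epimer) | C=C(C)[C@@H](C=O)C[C@]1(C)[C@@H](C)[C@H](O[Si](C)(C)C(C)(C)C)CC[C@H]1C=O | intermediate
21 | (3R,4R,5R,7S,9S,10R)-3-(tert-butyldimethylsilyloxy)-9-hydroxyeremophil-11-en-8-one | C=C(C)[C@@H]1C[C@]2(C)[C@@H](C)[C@H](O[Si](C)(C)C(C)(C)C)CC[C@H]2[C@H](O)C1=O | intermediate
22 | (E)-3-methylpent-2-enoic acid | CC/C(C)=C/C(=O)O | starting material
23 | 3-O-TBS 9-[(E)-3-methylpent-2-enoate] | C=C(C)[C@@H]1C[C@]2(C)[C@@H](C)[C@H](O[Si](C)(C)C(C)(C)C)CC[C@H]2[C@H](OC(=O)/C=C(\C)CC)C1=O | intermediate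
24 | 3-hydroxy 9-[(E)-3-methylpent-2-enoate] | C=C(C)[C@@H]1C[C@]2(C)[C@@H](C)[C@H](O)CC[C@H]2[C@H](OC(=O)/C=C(\C)CC)C1=O | intermediate
25 | angelic acid | C/C=C(/C)C(=O)O | starting material
26 | angelic 2,4,6-trichlorobenzoic anhydride | C/C=C(/C)C(=O)OC(=O)c1c(Cl)cc(Cl)cc1Cl | intermediate
27 | CNP0301161.1 | C=C(C)[C@@H]1C[C@]2(C)[C@@H](C)[C@H](OC(=O)/C(C)=C\C)CC[C@H]2[C@H](OC(=O)/C=C(\C)CC)C1=O | target

Total step count: 13. Longest linear sequence: 13 steps (1 to 27).

Steps most likely to fail

Step 10. Three things may go wrong. The C9 formyl group may take the donor role and lead to the 9-oxo-8-hydroxy regioisomer. The amine may move C11=C12 into conjugation with the C8 carbonyl before or after closure. Carbene addition to two α-branched aldehydes may also be slow enough for oxidation or oligomerisation to compete.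

The fallback sets out from 20 and returns at 23. It makes C8–C9 reductively, without base and without a choice of donor. SmI2 (THF, t-BuOH, −78 °C → rt) couples the two formyl groups in an intramolecular pinacol reaction. Chelation favours a cis-diol, and the 1,3-diaxial clash with the C5 methyl group disfavours an axial C9 oxygen. The 8α,9α-diol F1 (C8–OH axial, C9–OH equatorial, C7 epimers carried along) is therefore expected. Steglich acylation with 22 should take the equatorial hydroxyl and give the C9 monoester F2. Dess–Martin oxidation of the remaining axial C8 hydroxyl, then brief exposure to Et3N to bring C7 to the equatorial isomer, gives 23.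

Step 1. The bulky α-silyl Grignard reagent may add with poor facial selectivity, may prefer 1,2-addition, or may leave an enolate that is protonated faster than it is alkylated.

The fallback sets out from 1, 2 and 3 and returns at 12. It takes the absolute configuration from a resolution instead of from catalysis. Steps 1 to 4 are run with achiral CuBr·SMe2 in place of the chiral catalyst. Compounds 6, 8, 9 and 12 then form together with the mirror-image keto ester F3, the mirror-image enol triflate F4, the mirror-image alkene F5 and the mirror-image hydroxy lactone F6. Acetylation with Candida antarctica lipase B and vinyl acetate in t-BuOMe should, by the empirical size rule for secondary alcohols, acylate the 3R alcohol to the acetate F7 and leave F6 untouched. After chromatographic separation, K2CO3/MeOH and then pyridinium p-toluenesulfonate in toluene return 12.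

Step 8. The Lewis acid may strip the silyl ether. The C9 alkoxide may capture formaldehyde and cyclise through an oxocarbenium ion. The new 1,1-disubstituted alkene may undergo a second ene reaction.

The fallback sets out from 17 and returns at 19. It replaces the Lewis acid process by an allylmetal addition. Ene-type chlorination with hypochlorous acid (Ca(OCl)2, solid CO2, CH2Cl2/H2O, 0 °C) should give the rearranged allylic chloride F8 (C7–Cl, isopropenyl). A Barbier reaction with indium powder, NaI and aqueous formaldehyde in THF then goes through the allylindium species. This species bonds to formaldehyde at its more substituted terminus C7 and delivers 19.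

Further compounds
F1 | step 10 | (3R,4R,5R,7S,8R,9S,10R)-3-(tert-butyldimethylsilyloxy)eremophil-11-ene-8,9-diol | C=C(C)[C@@H]1C[C@]2(C)[C@@H](C)[C@H](O[Si](C)(C)C(C)(C)C)CC[C@H]2[C@H](O)[C@@H]1O
F2 | step 10 | 9-[(E)-3-methylpent-2-enoate] of F1 | C=C(C)[C@@H]1C[C@]2(C)[C@@H](C)[C@H](O[Si](C)(C)C(C)(C)C)CC[C@H]2[C@H](OC(=O)/C=C(\C)CC)[C@@H]1O
F3 | step 1 | mirror image of 6 | COC(=O)C[C@@]1(C)C(=O)CCC[C@@H]1C[Si](C)(C)OC(C)C
F4 | step 1 | mirror image of 8 | COC(=O)C[C@@]1(C)C(OS(=O)(=O)C(F)(F)F)=CCC[C@@H]1C[Si](C)(C)OC(C)C
F5 | step 1 | mirror image of 9 | COC(=O)C[C@@]1(C)C(C)=CCC[C@@H]1C[Si](C)(C)OC(C)C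
F6 | step 1 | mirror image of 12 | O=C1C[C@@]2(C)[C@H](C)[C@@H](O)CC[C@@H]2CO1
F7 | step 1 | 3-O-acetate of 12 | O=C1C[C@]2(C)[C@@H](C)[C@H](OC(C)=O)CC[C@H]2CO1
F8 | step 8 | C7 allylic chloride from 17 (C7 epimers) | C=C(C)C(Cl)C[C@]1(C)[C@@H](C)[C@H](O[Si](C)(C)C(C)(C)C)CC[C@H]1CO
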